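The bond on which everything rests joins C1 of the geranyl chain to C6 of ring A. The enantiopure flavanone core is assembled first by Rh-catalysed asymmetric 1,4-addition of an arylboronic acid to a chromone, with every phenol capped as a MOM ether except the chelated C5–OH. The key step then joins this core to geraniol itself on acidic alumina: an ortho-allylation that makes the C1–C6 bond from C6–H and the allylic alcohol, losing only water. It exploits the fact that C6, flanked by O5 and O7 of the phloroglucinol ring A, is the only unsubstituted carbon ortho to the one free hydroxyl (C4a is blocked). Acidic removal of three MOM groups finishes the synthesis.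

Key step: step 5

Assumption: the sense of induction in step 4 is taken to follow the usual stereochemical model for Rh/biaryl-diphosphine 1,4-additions to cyclic enones, under which the (S)-ligand gives the (2S)-flavanone; if the sense proves opposite, the antipodal ligand is used.

Step 1
Reactants: 1 5,7-dihydroxy-4H-chromen-4-one
Product: 2 5-hydroxy-7-(methoxymethoxy)-4H-chromen-4-one
Conditions: MOMCl (1.1 equiv), K2CO3, acetone, 0 °C to rt
Reagents that add atoms: chloromethyl methyl ether, COCCl
Why: Williamson-type O-alkylation takes place at the acidic, unchelated 7-OH, while the 5-OH stays locked in its hydrogen bond to C4=O and remains free for the later ortho-direction.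

Step 2
Reactants: 3 4-bromobenzene-1,2-diol
Product: 4 4-bromo-1,2-bis(methoxymethoxy)benzene
Conditions: MOMCl (2.5 equiv), K2CO3, acetone, N2, 0 °C to rt
Reagents that add atoms: chloromethyl methyl ether, COCCl
Why: Double Williamson-type O-alkylation of the catechol gives acetal ethers that should withstand the organolithium and the aqueous Rh step and leave together with the 7-O-MOM group at the end.

Step 3
Reactants: 4 4-bromo-1,2-bis(methoxymethoxy)benzene
Product: 7 [3,4-bis(methoxymethoxy)phenyl]boronic acid, via aryllithium 5 (not isolated), via lithium aryltriisopropoxyborate 6 (not isolated)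
Conditions: n-BuLi, THF, −78 °C; B(OiPr)3, −78 °C to rt; aq. NH4Cl
Reagents that add atoms: triisopropyl borate, CC(C)OB(OC(C)C)OC(C)C; water, O
Why: Bromine–lithium exchange at −78 °C is faster than MOM-directed ortho-deprotonation, and trapping of the aryllithium with the borate ester followed by mild hydrolysis gives the boronic acid (lithiation–borylation).

Step 4
Reactants: 2 5-hydroxy-7-(methoxymethoxy)-4H-chromen-4-one; 7 [3,4-bis(methoxymethoxy)phenyl]boronic acid
Product: 8 (2S)-2-[3,4-bis(methoxymethoxy)phenyl]-5-hydroxy-7-(methoxymethoxy)-2,3-dihydro-4H-chromen-4-one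
Conditions: 7 (2 equiv), [Rh(OH)(cod)]2 (2.5 mol%), (S)-MeO-F12-BIPHEP (5.5 mol%), CH2Cl2/H2O, 20 °C
Reagents that add atoms: none
Why: In this Rh(I)-catalysed asymmetric 1,4-addition of an arylboronic acid to a chromone (Hayashi–Miyaura reaction) the aryl–rhodium species inserts the C2=C3 bond on the face left open by the electron-poor (S)-biaryl diphosphine, which sets C2 as S under catalyst control, and base-free protonolysis of the oxa-π-allyl rhodium should release the flavanone without ring opening.

Step 5
Reactants: 8 (2S)-2-[3,4-bis(methoxymethoxy)phenyl]-5-hydroxy-7-(methoxymethoxy)-2,3-dihydro-4H-chromen-4-one; 9 geraniol, (2E)-3,7-dimethylocta-2,6-dien-1-ol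
Product: 10 (2S)-2-[3,4-bis(methoxymethoxy)phenyl]-6-[(2E)-3,7-dimethylocta-2,6-dien-1-yl]-5-hydroxy-7-(methoxymethoxy)-2,3-dihydro-4H-chromen-4-one
Conditions: 9 (2 equiv), acidic Al2O3 (Brockmann I, activated), ClCH2CH2Cl, 80 °C
Reagents that add atoms: none
Why: The chelated C5–OH/C4=O unit binds a surface aluminium site as an aryloxide, while geraniol is ionised at a neighbouring acidic site to an allyl cation held on the surface; the ortho carbon C6 captures the primary terminus C1 of this cation in a templated Friedel–Crafts (SEAr) step, and loss of the C6 proton restores ring A with water as the only by-product. The closest known reaction type is the alumina-promoted ortho-allylation of phenols with allylic alcohols, known for the geranylation of resorcinols with geraniol. No ring is closed and no stereocentre is formed: the 2E geometry should be carried over from geraniol because capture at C1 is faster than isomerisation of the surface-bound cation, and C2 is untouched because no base is present. The step needs C6 over C8, C- over O-alkylation, linear over branched attachment and ring A over ring B. C6 is the only unsubstituted carbon ortho to the only free hydroxyl (C4a is blocked) and is activated by O5, O7 and O1, whereas C8 lies para to that hydroxyl and out of reach of the templated electrophile; the other phenols are MOM ethers. Attack at the unhindered primary terminus gives the linear geranyl group, and any O-allyl ether formed should re-ionise on the surface and funnel to the C-allyl product.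

Step 6
Reactants: 10 (2S)-2-[3,4-bis(methoxymethoxy)phenyl]-6-[(2E)-3,7-dimethylocta-2,6-dien-1-yl]-5-hydroxy-7-(methoxymethoxy)-2,3-dihydro-4H-chromen-4-one
Product: 11 nymphaeol A, (2S)-2-(3,4-dihydroxyphenyl)-6-[(2E)-3,7-dimethylocta-2,6-dien-1-yl]-5,7-dihydroxy-2,3-dihydro-4H-chromen-4-one
Conditions: 3 M aq. HCl, MeOH, 40 °C, short reaction time
Reagents that add atoms: none
Why: Acid-catalysed acetal solvolysis (transacetalisation to the methanol-derived formal) removes all three MOM groups; C2 cannot epimerise under acid because enolisation touches only C3, and the trisubstituted alkenes should tolerate brief exposure to dilute methanolic HCl.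

Compound list
1 | 5,7-dihydroxy-4H-chromen-4-one | O=c1ccoc2cc(O)cc(O)c12 | starting material
2 | 5-hydroxy-7-(methoxymethoxy)-4H-chromen-4-one | O=c1ccoc2cc(OCOC)cc(O)c12 | intermediate
3 | 4-bromobenzene-1,2-diol | Oc1ccc(Br)cc1O | starting material
4 | 4-bromo-1,2-bis(methoxymethoxy)benzene | COCOc1ccc(Br)cc1OCOC | intermediate
5 | [3,4-bis(methoxymethoxy)phenyl]lithium (not isolated) | [Li]c1ccc(OCOC)c(OCOC)c1 | intermediate
6 | lithium [3,4-bis(methoxymethoxy)phenyl]tri(propan-2-yloxy)borate (not isolated) | [Li+].COCOc1ccc([B-](OC(C)C)(OC(C)C)OC(C)C)cc1OCOC | intermediate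
7 | [3,4-bis(methoxymethoxy)phenyl]boronic acid | COCOc1ccc(B(O)O)cc1OCOC | intermediate
8 | (2S)-2-[3,4-bis(methoxymethoxy)phenyl]-5-hydroxy-7-(methoxymethoxy)-2,3-dihydro-4H-chromen-4-one | O=C1C[C@@H](c2ccc(OCOC)c(OCOC)c2)Oc2cc(OCOC)cc(O)c12 | intermediate
9 | geraniol, (2E)-3,7-dimethylocta-2,6-dien-1-ol | CC(C)=CCC/C(C)=C/CO | starting material
10 | (2S)-2-[3,4-bis(methoxymethoxy)phenyl]-6-[(2E)-3,7-dimethylocta-2,6-dien-1-yl]-5-hydroxy-7-(methoxymethoxy)-2,3-dihydro-4H-chromen-4-one | CC(C)=CCC/C(C)=C/Cc1c(OCOC)cc2c(c1O)C(=O)C[C@@H](c1ccc(OCOC)c(OCOC)c1)O2 | intermediate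
11 | nymphaeol A, (2S)-2-(3,4-dihydroxyphenyl)-6-[(2E)-3,7-dimethylocta-2,6-dien-1-yl]-5,7-dihydroxy-2,3-dihydro-4H-chromen-4-one | CC(C)=CCC/C(C)=C/Cc1c(O)cc2c(c1O)C(=O)C[C@@H](c1ccc(O)c(O)c1)O2 | target

Total step count: 6
Longest linear sequence: 5 steps (steps 2, 3, 4, 5 and 6, from 3 to 11)

Steps most likely to fail

Step 5 (key step). Ionisation of geraniol on the surface may outrun its capture by the arene, leading to isomerisation of the allyl cation (loss of E geometry, branched attachment) or cyclisation of the chain. Attack at C8, partial loss of MOM acetals on the acidic surface, slow reaction of the chelated phenol and erosion of C2 by reversible ring opening on basic surface sites are also possible. The fallback sets out from 8 and comes back at 10. It replaces the C–H allylation by a halogenation and cross-coupling pair under neutral conditions. Ortho-iodination of 8 with benzyltrimethylammonium dichloroiodate and CaCO3 in CH2Cl2–MeOH at rt is expected to be directed to C6 by the free 5-OH and to give (2S)-2-[3,4-bis(methoxymethoxy)phenyl]-5-hydroxy-6-iodo-7-(methoxymethoxy)-2,3-dihydro-4H-chromen-4-one F1. Tributyl[(2E)-3,7-dimethylocta-2,6-dien-1-yl]stannane F2 is prepared from geranyl chloride and tributylstannyllithium in THF. Stille coupling of F1 with F2 (Pd2(dba)3, tri(2-furyl)phosphine, DMF, 60 °C) should then give 10, with reductive elimination through the unhindered primary allyl terminus.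

Step 4. Facial discrimination on the 5-hydroxychromone may be insufficient, and protonolysis of the aryl–rhodium species (protodeboronation) may outrun insertion into the electron-rich chromone when the diphosphine catalyst is used. The fallback sets out from 2 and 7 and comes back at 8. It gives up asymmetric catalysis for resolution. Conjugate addition with the more active achiral catalyst [Rh(OH)(cod)]2 in dioxane/H2O should give racemic (2RS)-2-[3,4-bis(methoxymethoxy)phenyl]-5-hydroxy-7-(methoxymethoxy)-2,3-dihydro-4H-chromen-4-one F3. Preparative HPLC on a chiral stationary phase (amylose tris(3,5-dimethylphenylcarbamate)) then separates the enantiomers and delivers 8.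

Step 6. Acid-catalysed addition of the flanking 5-OH or 7-OH to the proximal double bond of the geranyl chain (chroman formation) and Markovnikov addition of methanol to the terminal alkene may compete with acetal cleavage. The fallback sets out from 8 and comes back at 11. It changes the protecting groups so that acid never meets the geranyl chain.
- The MOM groups are removed from 8 before any alkene is present (HCl, MeOH) to give (2S)-eriodictyol F4.
- Silylation (TBSCl, imidazole, DMF) caps O7, O3' and O4' and leaves the chelated 5-OH, giving (2S)-2-[3,4-bis(tert-butyldimethylsilyloxy)phenyl]-7-(tert-butyldimethylsilyloxy)-5-hydroxy-2,3-dihydro-4H-chromen-4-one F5.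
- Ortho-iodination as described for step 5 gives the corresponding 6-iodo tris-silyl ether F6.
- Stille coupling of F6 with the stannane F2 gives the 6-geranyl tris-silyl ether F7.
- Et3N·3HF in THF at 0 °C releases 11 under nearly neutral conditions.

Further compounds
F1 | step 5 | (2S)-2-[3,4-bis(methoxymethoxy)phenyl]-5-hydroxy-6-iodo-7-(methoxymethoxy)-2,3-dihydro-4H-chromen-4-one | O=C1C[C@@H](c2ccc(OCOC)c(OCOC)c2)Oc2cc(OCOC)c(I)c(O)c12
F2 | step 5 | tributyl[(2E)-3,7-dimethylocta-2,6-dien-1-yl]stannane | CC(C)=CCC/C(C)=C/C[Sn](CCCC)(CCCC)CCCC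
F3 | step 4 | (2RS)-2-[3,4-bis(methoxymethoxy)phenyl]-5-hydroxy-7-(methoxymethoxy)-2,3-dihydro-4H-chromen-4-one (racemate) | O=C1CC(c2ccc(OCOC)c(OCOC)c2)Oc2cc(OCOC)cc(O)c12
F4 | step 6 | (2S)-eriodictyol, (2S)-2-(3,4-dihydroxyphenyl)-5,7-dihydroxy-2,3-dihydro-4H-chromen-4-one | O=C1C[C@@H](c2ccc(O)c(O)c2)Oc2cc(O)cc(O)c12
F5 | step 6 | (2S)-2-[3,4-bis(tert-butyldimethylsilyloxy)phenyl]-7-(tert-butyldimethylsilyloxy)-5-hydroxy-2,3-dihydro-4H-chromen-4-one | O=C1C[C@@H](c2ccc(O[Si](C)(C)C(C)(C)C)c(O[Si](C)(C)C(C)(C)C)c2)Oc2cc(O[Si](C)(C)C(C)(C)C)cc(O)c12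
F6 | step 6 | (2S)-2-[3,4-bis(tert-butyldimethylsilyloxy)phenyl]-7-(tert-butyldimethylsilyloxy)-5-hydroxy-6-iodo-2,3-dihydro-4H-chromen-4-one | O=C1C[C@@H](c2ccc(O[Si](C)(C)C(C)(C)C)c(O[Si](C)(C)C(C)(C)C)c2)Oc2cc(O[Si](C)(C)C(C)(C)C)c(I)c(O)c12
F7 | step 6 | (2S)-2-[3,4-bis(tert-butyldimethylsilyloxy)phenyl]-7-(tert-butyldimethylsilyloxy)-6-[(2E)-3,7-dimethylocta-2,6-dien-1-yl]-5-hydroxy-2,3-dihydro-4H-chromen-4-one | CC(C)=CCC/C(C)=C/Cc1c(O[Si](C)(C)C(C)(C)C)cc2c(c1O)C(=O)C[C@@H](c1ccc(O[Si](C)(C)C(C)(C)C)c(O[Si](C)(C)C(C)(C)C)c1)O2
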